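Readings and results are simulated from invented constants.

The readings show no slowness to wait for: in the dawn run target stands at 17.6 % after 0.625 d and at 17.6 % after 5.00 d, with substrate at 0 %. So the question is how substrate divides, not how long it takes.

| flask | substrate | partner | temperature | remark | time |
|---|---|---|---|---|---|
| midnight | 10 mM | 2.5 equiv | −10 °C | run made earlier |  |
| dawn | 10 mM | 1.7 equiv | 5 °C | run made earlier |  |
| summer | 10 mM | 3.8 equiv | −10 °C | run made earlier |  |
| north-east | 10 mM (in portions, 2, over 20 h) | 2.50 equiv | 5 °C | first portion at the start, last at 20 h | 4.0 d |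
| east | 10 mM | 2.50 equiv (fed, over 20 h) |  | the addition at −25 °C, then warmed to 5 °C; the feed brings no volume worth counting | 4.0 d |
| west | 10 mM | 2.50 equiv (fed, over 20 h) | 5 °C | all else is in the flask from the start; the feed brings no volume worth counting | 4.0 d |
| south-west | 10 mM (fed, over 20 h) | 2.50 equiv | 5 °C | all else is in the flask from the start; the feed brings no volume worth counting | 4.0 d |

| run | time / d | target / % | substrate / % |
|---|---|---|---|
| midnight | 2.00 | 46.2 | 0 |
| midnight | 4.00 | 46.5 | 0 |
| midnight | 6.00 | 46.8 | 0.1 |
| midnight | 8.00 | 46.0 | 0.3 |
| dawn | 0.625 | 17.6 | 0 |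
| dawn | 1.67 | 17.2 | 0.2 |
| dawn | 3.00 | 17.4 | 0 |
| dawn | 5.00 | 17.6 | 0 |
| summer | 1.25 | 57.6 | 0.1 |
| summer | 4.00 | 58.3 | 0.4 |
| summer | 6.00 | 58.0 | 0.5 |
| summer | 10.0 | 57.8 | 0 |

(each reading ± 0.5 percentage points)

* the best flask by amount of target, in percent of the substrate charged; "all alike" if 1.5 percentage points covers them all (north-east / east / west / south-west / all alike)
* amount of target at the end, in percent of the substrate charged, north-east
* amount of target at the end, in percent of the substrate charged, east
* amount of target at the end, in percent of the substrate charged, west
* amount of target at the end, in percent of the substrate charged, south-west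

Let substrate leave by a first-order loss and by reaction with partner, and write r for the partner concentration at which the two exits run equally fast. At partner level b the share going to target is b/(b+r). Integrated over a batch with substrate charge A, partner charge B and target P, this gives A = P + r·ln(B/(B−P)).

Dawn gives r = 75.4 mM at 5 °C: this break-even partner level is a selectivity factor with a unit. Midnight gives 26.0 mM and summer 25.6 mM at −10 °C, a real check, since their partner charges differ.

My reckoning: at full partner, north-east and south-west share 24.9 %. Dawn's substrate is below one percent at its first reading, so its lifetime is under 3.26 h. West's feed brings at most 4.07 mM in that time, a share below 5.40 %. With r lower in the cold, where full partner would give 49.0 %, I put east first, near that share.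

The forecast, a little below my first figure, says east, with 23.8 %, 42 %, 3 % and 23.8 %, on the ground “With first-order loss, dosing substrate changes nothing”.

The flasks give east as best, with 19.0 %, 45.0 %, 0.600 % and 18.7 %.

    crystals ⇌ target, rate k1*(cs1 - [target]) while solid is left; crystals form when [target] > cs1 (solubility = 0.150 mM, k = 1.14 h⁻¹)
    substrate → side product (k = 2.48 h⁻¹, Ea = 89.0 kJ mol⁻¹)
    partner → decomposed reagent (k = 0.0265 h⁻¹, Ea = 89.0 kJ mol⁻¹)
    substrate + partner → target (k = 31.3 M⁻¹ h⁻¹, Ea = 43.0 kJ mol⁻¹)
    (constants at 5 °C)

In north-east the partner's half-life of 26.2 h is longer than the 20 h wait, and 56.1 % of the partner stands at the last addition, which is 14.0 mM. There r gives that portion a share of 15.7 %, and with the 11.7 % already made, north-east comes to 19.5 % against 19.0 %. In west substrate reaches the midpoint of its turnover by 0.278 h, the feed brings 0.501 mM in one lifetime, and r gives 0.664 % against 0.600 %.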